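**Retrosynthetic overview**
1. Ring labels: A = 4-hydroxy-3-aryloxyphenyl, B = 1,3-phenylene, C = 3,4-dihydroxy-5-aryloxyphenyl, D = 1,4-phenylene. The strategy rests on the two sp3-sp3 bonds between benzylic carbons that hold the 19-membered ring, A-CH2-CH2-D and B-CH2-CH2-C. Each is what a benzyl radical pair gives on recombination, so each is the retron of ArCH2-S-CH2Ar.
2. The target comes from its trimethyl ether by BBr3 cleavage. A sulfur atom is then written into each bridge, which leads back to a 21-membered dithia macrocycle (double photochemical sulfur extrusion in the forward sense).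
3. The B/C sulfide is opened to a seco bis(benzyl bromide) plus sulfide ion. The A/D sulfide is opened to a ring A benzyl bromide and a ring D thioacetate.
4. The A-O-B half comes from a Chan-Lam coupling of isovanillin, and the C-O-D half from an SNAr on 4-fluorobenzaldehyde. All four bridge carbons start as CHO or CO2Me carbons.
5. Ring order: one macrocyclisation by thiolate SN2 gives the 21-membered ring, which then contracts 21 to 20 to 19. No other ring is built.

Key step: step 12

Remark: the target has no stereocentre, and its flexible 19-membered ring carries no stable axis or plane of chirality. The SMILES has no stereodescriptor. The compound is therefore treated as achiral, and no enantiomer has to be selected.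

**Step 1**
Reactants: 1 isovanillin (3-hydroxy-4-methoxybenzaldehyde); 2 3-(methoxycarbonyl)phenylboronic acid
Product: 3 methyl 3-(5-formyl-2-methoxyphenoxy)benzoate
Conditions: Cu(OAc)2 (1 equiv), pyridine (5 equiv), 4 Å MS, CH2Cl2, dry air, rt; 2 in 1.5 equiv
Reagents that add atoms: none
Why: Chan-Lam O-arylation (transmetallation to the copper phenoxide, oxidation to Cu(III), C-O reductive elimination) runs at room temperature, so the aldehyde and the ester are untouched and the only free OH of ring A is arylated.

**Step 2**
Reactants: 3 methyl 3-(5-formyl-2-methoxyphenoxy)benzoate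
Product: 4 methyl 3-[5-(hydroxymethyl)-2-methoxyphenoxy]benzoate
Conditions: NaBH4, MeOH/THF, 0 °C
Reagents that add atoms: none
Why: Chemoselective borohydride reduction, in which the aryl aldehyde is reduced within minutes at 0 °C while the aromatic methyl ester is inert to NaBH4.

**Step 3**
Reactants: 4 methyl 3-[5-(hydroxymethyl)-2-methoxyphenoxy]benzoate
Product: 5 methyl 3-[5-(bromomethyl)-2-methoxyphenoxy]benzoate
Conditions: PBr3 (0.4 equiv), CH2Cl2, 0 °C; cold NaHCO3 wash, used crude at once
Reagents that add atoms: phosphorus tribromide, BrP(Br)Br
Why: Bromodehydroxylation through a phosphite ester and bromide displacement is fast for this p-methoxy-activated benzylic alcohol, spares ester and ethers, and needs no chromatography of the labile bromide.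

**Step 4**
Reactants: 6 methyl 3-hydroxy-4,5-dimethoxybenzoate; 7 4-fluorobenzaldehyde
Product: 8 methyl 3-(4-formylphenoxy)-4,5-dimethoxybenzoate
Conditions: K2CO3, DMF, 120 °C
Reagents that add atoms: none
Why: Nucleophilic aromatic substitution by addition-elimination, in which the para-formyl group stabilises the Meisenheimer adduct and fluoride is the best leaving group for this mechanism, so the phenoxide of 6 forms the C-O-D ether.

**Step 5**
Reactants: 8 methyl 3-(4-formylphenoxy)-4,5-dimethoxybenzoate
Product: 9 methyl 3-[4-(hydroxymethyl)phenoxy]-4,5-dimethoxybenzoate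
Conditions: NaBH4, MeOH/THF, 0 °C
Reagents that add atoms: none
Why: Chemoselective borohydride reduction of the aldehyde beside an unreactive aromatic methyl ester, as in step 2.

**Step 6**
Reactants: 9 methyl 3-[4-(hydroxymethyl)phenoxy]-4,5-dimethoxybenzoate
Product: 10 methyl 3-[4-(bromomethyl)phenoxy]-4,5-dimethoxybenzoate
Conditions: PBr3 (0.4 equiv), CH2Cl2, 0 °C
Reagents that add atoms: phosphorus tribromide, BrP(Br)Br
Why: Bromodehydroxylation of a primary benzylic alcohol with PBr3, giving a p-aryloxybenzyl bromide that is only moderately activated and can be handled normally.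

**Step 7**
Reactants: 10 methyl 3-[4-(bromomethyl)phenoxy]-4,5-dimethoxybenzoate
Product: 11 methyl 3-{4-[(acetylsulfanyl)methyl]phenoxy}-4,5-dimethoxybenzoate
Conditions: KSAc, DMF, rt
Reagents that add atoms: potassium thioacetate, CC(=O)[S-].[K+]
Why: SN2 displacement of the benzylic bromide by the soft thioacetate anion installs sulfur as a storable masked thiol that cannot oxidise to a disulfide.

**Step 8**
Reactants: 11 methyl 3-{4-[(acetylsulfanyl)methyl]phenoxy}-4,5-dimethoxybenzoate; 5 methyl 3-[5-(bromomethyl)-2-methoxyphenoxy]benzoate
Product: 13 open-chain A/D thioether diester, via ring D benzyl thiol 12 (not isolated)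
Conditions: NaOMe (1.0 equiv), degassed MeOH/THF, 0 °C, 20 min; then 5 in THF, 0 °C to rt, Ar
Reagents that add atoms: none
Why: Methanolysis of the thioester with exactly one equivalent of methoxide frees the thiolate of 12 (the methyl esters can only exchange degenerately), and this thiolate S-alkylates bromide 5 by SN2 faster than methanol can solvolyse it, while exclusion of oxygen suppresses disulfide formation.

**Step 9**
Reactants: 13 open-chain A/D thioether diester
Product: 14 open-chain A/D thioether diol (CH2OH on rings B and C)
Conditions: LiAlH4, THF, 0 °C to rt; aqueous NaOH work-up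
Reagents that add atoms: none
Why: Lithium aluminium hydride reduction takes both aromatic esters to primary benzylic alcohols and does not touch the thioether, the diaryl ethers or the methyl ethers.

**Step 10**
Reactants: 14 open-chain A/D thioether diol
Product: 15 seco bis(benzyl bromide) (CH2Br on rings B and C)
Conditions: CBr4, PPh3, CH2Cl2, 0 °C; short silica plug, used promptly
Reagents that add atoms: carbon tetrabromide, BrC(Br)(Br)Br
Why: The Appel reaction activates both alcohols as alkoxyphosphonium ions under neutral conditions, so the p-methoxybenzyl-type sulfide sees no acid, and the weakly nucleophilic dibenzyl sulfide is not expected to be alkylated in cold CH2Cl2.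

**Step 11**
Reactants: 15 seco bis(benzyl bromide)
Product: 16 21-membered dithia macrocycle trimethyl ether
Conditions: 15 in THF and Na2S·9H2O in EtOH/H2O (9:1), both added by syringe pump over 12 h to degassed EtOH/THF, rt, Ar, final ca. 1 mM
Reagents that add atoms: sodium sulfide (as nonahydrate), [Na+].[Na+].[S-2]
Why: Double SN2 thioetherification under pseudo-high dilution, as used for thiacyclophanes, in which the second displacement is intramolecular and closes an unstrained 21-membered ring faster than a second molecule can be met.

**Step 12**
Reactants: 16 21-membered dithia macrocycle trimethyl ether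
Product: 19 bis(bibenzyl) macrocycle trimethyl ether, via B/C-monothia macrocycle 17 (not isolated), via A/D-monothia macrocycle 18 (not isolated)
Conditions: hν (254 nm, quartz), P(OMe)3 (neat, degassed), ca. 2 mM, Ar, rt; stopped when 17 and 18 are consumed
Reagents that add atoms: none
Why: Excitation of an arylmethyl sulfide chromophore homolyses a benzylic C-S bond, the thiyl radical adds to P(OMe)3, and beta-scission of the phosphoranyl radical releases (MeO)3P=S and a second benzyl radical, so each bridge ends as a benzyl radical pair that collapses to ArCH2-CH2Ar. The closest known reaction type is the photochemical desulfurisation of dibenzyl sulfide and of dithia[3.3]cyclophanes in trialkyl phosphite, which gives bibenzyl and [2.2]cyclophanes. Each ring is closed by intramolecular radical-radical recombination of a biradical held together by the other bridge and both diaryl ethers: the 21-membered ring recloses as a 20-membered ring (17 or 18) and this recloses as the 19-membered ring of 19, forming the A-CH2-CH2-D and B-CH2-CH2-C bonds. No stereocentre is formed. The step needs recombination inside the tethered pair to win over hydrogen abstraction, oxygen trapping and intermolecular coupling, which should hold because benzyl radicals abstract hydrogen from phosphite C-H bonds only sluggishly and cannot disproportionate, the tethered partner has an effective molarity far above the steady-state radical concentration, and oxygen is excluded. The A/D and B/C pairing should not scramble, because simultaneous opening of both bridges is improbable at the low steady-state radical concentration and the pairing was fixed in steps 8 and 11.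

**Step 13**
Reactants: 19 bis(bibenzyl) macrocycle trimethyl ether
Product: 20 target CNP0495401.0
Conditions: BBr3 (8 equiv), CH2Cl2, -78 °C to rt; ice-water quench, work-up under Ar
Reagents that add atoms: none
Why: Lewis-acid aryl methyl ether cleavage, in which bromide attacks the methyl carbon of each BBr3-complexed OMe by SN2, whereas the diaryl ether oxygens carry no sp3 carbon and survive; all three phenols are released on hydrolysis.

**Compound list**
1 | isovanillin (3-hydroxy-4-methoxybenzaldehyde, ring A) | COc1ccc(C=O)cc1O | starting material
2 | 3-(methoxycarbonyl)phenylboronic acid (ring B) | COC(=O)c1cccc(B(O)O)c1 | starting material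
3 | methyl 3-(5-formyl-2-methoxyphenoxy)benzoate | COC(=O)c1cccc(Oc2cc(C=O)ccc2OC)c1 | intermediate
4 | methyl 3-[5-(hydroxymethyl)-2-methoxyphenoxy]benzoate | COC(=O)c1cccc(Oc2cc(CO)ccc2OC)c1 | intermediate
5 | methyl 3-[5-(bromomethyl)-2-methoxyphenoxy]benzoate | COC(=O)c1cccc(Oc2cc(CBr)ccc2OC)c1 | intermediate
6 | methyl 3-hydroxy-4,5-dimethoxybenzoate (ring C) | COC(=O)c1cc(O)c(OC)c(OC)c1 | starting material
7 | 4-fluorobenzaldehyde (ring D) | O=Cc1ccc(F)cc1 | starting material
8 | methyl 3-(4-formylphenoxy)-4,5-dimethoxybenzoate | COC(=O)c1cc(OC)c(OC)c(Oc2ccc(C=O)cc2)c1 | intermediate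
9 | methyl 3-[4-(hydroxymethyl)phenoxy]-4,5-dimethoxybenzoate | COC(=O)c1cc(OC)c(OC)c(Oc2ccc(CO)cc2)c1 | intermediate
10 | methyl 3-[4-(bromomethyl)phenoxy]-4,5-dimethoxybenzoate | COC(=O)c1cc(OC)c(OC)c(Oc2ccc(CBr)cc2)c1 | intermediate
11 | methyl 3-{4-[(acetylsulfanyl)methyl]phenoxy}-4,5-dimethoxybenzoate | COC(=O)c1cc(OC)c(OC)c(Oc2ccc(CSC(C)=O)cc2)c1 | intermediate
12 | methyl 3,4-dimethoxy-5-[4-(sulfanylmethyl)phenoxy]benzoate (present in the flask as its sodium thiolate, not isolated) | COC(=O)c1cc(OC)c(OC)c(Oc2ccc(CS)cc2)c1 | intermediate
13 | open-chain diester with the ring A CH2-S-CH2 ring D thioether | COC(=O)c1cccc(Oc2cc(CSCc3ccc(Oc4cc(C(=O)OC)cc(OC)c4OC)cc3)ccc2OC)c1 | intermediate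
14 | open-chain A/D thioether diol (CH2OH on rings B and C) | OCc1cccc(Oc2cc(CSCc3ccc(Oc4cc(CO)cc(OC)c4OC)cc3)ccc2OC)c1 | intermediate
15 | seco bis(benzyl bromide) (CH2Br on rings B and C) | BrCc1cccc(Oc2cc(CSCc3ccc(Oc4cc(CBr)cc(OC)c4OC)cc3)ccc2OC)c1 | intermediate
16 | 21-membered dithia macrocycle trimethyl ether (A-CH2SCH2-D and B-CH2SCH2-C) | COc1ccc2cc1Oc1cccc(c1)CSCc1cc(OC)c(OC)c(c1)Oc1ccc(cc1)CSC2 | intermediate
17 | 20-membered monothia macrocycle keeping the B/C sulfide (A-CH2CH2-D formed, not isolated) | COc1ccc2cc1Oc1cccc(c1)CSCc1cc(OC)c(OC)c(c1)Oc1ccc(cc1)CC2 | intermediate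
18 | 20-membered monothia macrocycle keeping the A/D sulfide (B-CH2CH2-C formed, not isolated) | COc1ccc2cc1Oc1cccc(c1)CCc1cc(OC)c(OC)c(c1)Oc1ccc(cc1)CSC2 | intermediate
19 | 19-membered bis(bibenzyl) macrocycle trimethyl ether | COc1ccc2cc1Oc1cccc(c1)CCc1cc(OC)c(OC)c(c1)Oc1ccc(cc1)CC2 | intermediate
20 | CNP0495401.0 (achiral) | Oc1ccc2cc1Oc1cccc(c1)CCc1cc(O)c(O)c(c1)Oc1ccc(cc1)CC2 | target

**Step count**
- Total step count: 13.
- Longest linear sequence: 10 steps (steps 4 to 13). The other branch, steps 1 to 3, joins at step 8.

**Steps most likely to fail**

*Step 12.* The biradical from a flexible large ring may be intercepted before it recloses, by hydrogen abstraction, adventitious oxygen or intermolecular coupling. Long irradiation at 254 nm may also start photochemical cleavage or rearrangement of the diaryl ethers. The fallback sets out from 16 and makes both C-C bonds ionically. Oxidation with mCPBA (CH2Cl2, 0 °C) should give the bis-sulfone F1. A double Ramberg-Bäcklund reaction with in situ halogenation (KOH, CCl4, t-BuOH) forms each bond by 1,3-elimination to an episulfone, which loses SO2. This should give the bis-stilbene macrocycle F2 as an E/Z mixture. Hydrogenation (H2, Pd/C, EtOAc) erases the alkene geometry and rejoins the route at 19.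

*Step 11.* Oligomerisation may outrun ring closure, and the benzylic bromides may solvolyse in the protic medium. The fallback sets out from 15 and closes the ring through an S-S bond.
- KSAc in DMF should give the bis(thioacetate) F3.
- NaOMe in degassed MeOH should give the dithiol F4.
- Iodine oxidation at high dilution (MeOH/CH2Cl2) should close the 22-membered cyclic disulfide F5.
- Sulfur contraction of the benzylic disulfide with tris(diethylamino)phosphine in benzene removes one sulfur atom and returns to the route at 16.

*Step 3.* The p-methoxy-activated benzylic bromide may ionise during work-up or storage, which leads to hydrolysis and Friedel-Crafts self-condensation. The fallback reverses the polarity of the A/D union and sets out from 4. A Mitsunobu reaction with thioacetic acid (PPh3, DIAD, THF, 0 °C) should give the ring A thioacetate F6. One equivalent of NaOMe then frees the ring A thiol F7 (not isolated). This thiol is S-alkylated by the more robust ring D bromide 10, so step 7 is dropped and the route is rejoined at 13.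

**Further compounds**
F1 | step 12 | 21-membered bis-sulfone macrocycle trimethyl ether | COc1ccc2cc1Oc1cccc(c1)CS(=O)(=O)Cc1cc(OC)c(OC)c(c1)Oc1ccc(cc1)CS(=O)(=O)C2
F2 | step 12 | 19-membered bis-stilbene macrocycle trimethyl ether (E/Z mixture, geometry not defined) | COc1ccc2cc1Oc1cccc(c1)C=Cc1cc(OC)c(OC)c(c1)Oc1ccc(cc1)C=C2
F3 | step 11 | seco bis(thioacetate) on rings B and C | CC(=O)SCc1cccc(Oc2cc(CSCc3ccc(Oc4cc(CSC(C)=O)cc(OC)c4OC)cc3)ccc2OC)c1
F4 | step 11 | seco dithiol on rings B and C | SCc1cccc(Oc2cc(CSCc3ccc(Oc4cc(CS)cc(OC)c4OC)cc3)ccc2OC)c1
F5 | step 11 | 22-membered macrocycle with B/C disulfide and A/D sulfide | COc1ccc2cc1Oc1cccc(c1)CSSCc1cc(OC)c(OC)c(c1)Oc1ccc(cc1)CSC2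
F6 | step 3 | methyl 3-{5-[(acetylsulfanyl)methyl]-2-methoxyphenoxy}benzoate | COC(=O)c1cccc(Oc2cc(CSC(C)=O)ccc2OC)c1
F7 | step 3 | methyl 3-[2-methoxy-5-(sulfanylmethyl)phenoxy]benzoate | COC(=O)c1cccc(Oc2cc(CS)ccc2OC)c1
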